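**Retrosynthetic overview**

1. Ring B and both stereocentres come from methyl ferulate 1 by way of silyl ether 2 and (2R,3S)-glycidate 3 (asymmetric epoxidation). The epoxide α-carbon becomes C-3 and the benzylic carbon becomes C-2.
2. C-4–C-4a disconnection: glycidate 3 plus triacetic acid lactone 4 (a masked triketide, used as its dianion 5) give acylmethyl pyrone 6.
3. Key disconnection: rings A and C of flavanonol 9 both unravel to 6. Forward, in one pot through 7 and 8, ring A closes first (C-4a–C-5, Claisen-type recyclization of the pyrone) and ring C second (O-1–C-2).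
4. Last disconnection: the 7-O-prenyl ether, 9 to target 10.

Assumption: the target is the (2R,3R)-trans flavanonol exactly as drawn, and the L-fructose-derived diacetate ketone used catalytically in step 2 (mirror image of the usual D-fructose-derived ketone, made from L-sorbose) is taken as available.

**Route**

Step 1
Reactants: 1 methyl (E)-3-(4-hydroxy-3-methoxyphenyl)prop-2-enoate (methyl ferulate)
Product: 2 methyl (E)-3-[4-(tert-butyldimethylsilyloxy)-3-methoxyphenyl]prop-2-enoate
Conditions: TBSCl (1.2 equiv), imidazole (2.5 equiv), DMF, 23 °C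
Reagents that add atoms: tert-butyldimethylsilyl chloride (TBSCl), CC(C)(C)[Si](C)(C)Cl
Why: Imidazole-promoted O-silylation (silyl ether protection) masks the phenol so that it survives the oxidant of step 2 and the amide base of step 3, and no stereocentre is involved.

Step 2
Reactants: 2 methyl (E)-3-[4-(tert-butyldimethylsilyloxy)-3-methoxyphenyl]prop-2-enoate
Product: 3 methyl (2R,3S)-3-[4-(tert-butyldimethylsilyloxy)-3-methoxyphenyl]oxirane-2-carboxylate (trans)
Conditions: 4,5-di-O-acetyl-1,2-O-isopropylidene-β-L-erythro-hexo-2,3-diulo-2,6-pyranose (0.3 equiv), KHSO5 (as Oxone, 5 equiv), NaHCO3, Bu4NHSO4 (cat.), CH3CN/aq Na2EDTA, 0 °C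
Reagents that add atoms: potassium peroxymonosulfate (KHSO5), [K+].[O-]S(=O)(=O)OO
Why: Shi asymmetric epoxidation, in which the chiral dioxirane formed from the ketone and KHSO5 transfers oxygen to the trans-cinnamate through a spiro transition state; the L-series ketone (mirror image of the D-fructose ketone that gives (2S,3R)-glycidates from cinnamates) sets C-2 as R and C-3 as S, and the ester keeps the electron-rich aryl epoxide isolable.

Step 3
Reactants: 3 methyl (2R,3S)-3-[4-(tert-butyldimethylsilyloxy)-3-methoxyphenyl]oxirane-2-carboxylate; 4 4-hydroxy-6-methyl-2H-pyran-2-one (triacetic acid lactone)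
Product: 6 6-{2-[(2R,3S)-3-[4-(tert-butyldimethylsilyloxy)-3-methoxyphenyl]oxiran-2-yl]-2-oxoethyl}-4-hydroxy-2H-pyran-2-one, via dilithio pyrone 5 (not isolated)
Conditions: 4 (2.2 equiv), LiN(iPr)2 (4.4 equiv), THF, −78 to −40 °C; then 3 (1.0 equiv), −78 to −20 °C; AcOH quench at −40 °C, extraction, crude product taken on
Reagents that add atoms: none
Why: Claisen-type C-acylation of the 6-methyl carbanion of pyrone dianion 5 by the ester (the known acylation of the triacetic acid lactone dianion) forms the C-4–C-4a bond; at low temperature the ester carbonyl reacts faster than the epoxide, and neither stereocentre is touched.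

Step 4
Reactants: 6 6-{2-[(2R,3S)-3-[4-(tert-butyldimethylsilyloxy)-3-methoxyphenyl]oxiran-2-yl]-2-oxoethyl}-4-hydroxy-2H-pyran-2-one
Product: 9 (2R,3R)-3,5,7-trihydroxy-2-(4-hydroxy-3-methoxyphenyl)-2,3-dihydro-4H-chromen-4-one (dihydroisorhamnetin), via pyrone methoxy ketol 7 (not isolated), via phloroglucinol methoxy ketol 8 (not isolated)
Conditions: Mg(OMe)2 (6 equiv), MeOH, 65 °C; then HCl (to about 1 M), 50 °C, same pot
Reagents that add atoms: none
Why: Proposed new method: methoxide removes the aryl silyl ether and the freed 4-hydroxyaryl epoxide is methanolysed at the benzylic carbon through its para-quinone methide (7); Mg(OMe)2 then opens the lactone to the magnesium-chelated (Z)-triketo ester, whose carbanion between the two ketones closes onto the ester to build ring A (8), which is the classical biomimetic Claisen recyclization of 6-acylmethyl-4-hydroxy-2-pyrones to 2-acylphloroglucinols; acid finally ionizes the 4-hydroxybenzylic methyl ether and the ortho phenol closes ring C 6-endo, which is the known acid cyclization of 2'-hydroxychalcone epoxides to dihydroflavonols; C-3 keeps the R configuration of the epoxide α-carbon and C-2 settles trans (2R) under thermodynamic control, any cis epimer being removed on crystallization.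

Step 5
Reactants: 9 (2R,3R)-3,5,7-trihydroxy-2-(4-hydroxy-3-methoxyphenyl)-2,3-dihydro-4H-chromen-4-one
Product: 10 (2R,3R)-3,5-dihydroxy-2-(4-hydroxy-3-methoxyphenyl)-7-(3-methylbut-2-enyloxy)-2,3-dihydro-4H-chromen-4-one
Conditions: prenyl bromide (1.1 equiv), K2CO3 (1.1 equiv), DMF, 0 to 23 °C, argon
Reagents that add atoms: 1-bromo-3-methylbut-2-ene (prenyl bromide), CC(C)=CCBr
Why: Williamson etherification under acidity control, because the 7-OH para to the C-4 carbonyl (a vinylogous acid, pKa about 7) is ionized by one equivalent of K2CO3 well ahead of the 4'-OH (pKa about 10), the chelated 5-OH and the 3-OH, so only O-7 is alkylated (SN2), and the mild air-free conditions leave C-2 and C-3 unchanged.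

**Compound list**

1 | methyl (E)-3-(4-hydroxy-3-methoxyphenyl)prop-2-enoate (methyl ferulate) | COC(=O)/C=C/c1ccc(O)c(OC)c1 | starting material
2 | methyl (E)-3-[4-(tert-butyldimethylsilyloxy)-3-methoxyphenyl]prop-2-enoate | COC(=O)/C=C/c1ccc(O[Si](C)(C)C(C)(C)C)c(OC)c1 | intermediate
3 | methyl (2R,3S)-3-[4-(tert-butyldimethylsilyloxy)-3-methoxyphenyl]oxirane-2-carboxylate | COC(=O)[C@@H]1O[C@H]1c1ccc(O[Si](C)(C)C(C)(C)C)c(OC)c1 | intermediate
4 | 4-hydroxy-6-methyl-2H-pyran-2-one (triacetic acid lactone) | CC1=CC(O)=CC(=O)O1 | starting material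
5 | dilithium salt of the triacetic acid lactone dianion (4-oxido-6-lithiomethyl-2H-pyran-2-one) | [Li+].[Li+].[CH2-]C1=CC([O-])=CC(=O)O1 | intermediate
6 | 6-{2-[(2R,3S)-3-[4-(tert-butyldimethylsilyloxy)-3-methoxyphenyl]oxiran-2-yl]-2-oxoethyl}-4-hydroxy-2H-pyran-2-one | O=C1C=C(O)C=C(CC(=O)[C@@H]2O[C@H]2c2ccc(O[Si](C)(C)C(C)(C)C)c(OC)c2)O1 | intermediate
7 | 4-hydroxy-6-[(3R)-3-hydroxy-4-(4-hydroxy-3-methoxyphenyl)-4-methoxy-2-oxobutyl]-2H-pyran-2-one (both C-4 epimers) | O=C1C=C(O)C=C(CC(=O)[C@H](O)C(OC)c2ccc(O)c(OC)c2)O1 | intermediate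
8 | (2R)-2-hydroxy-3-(4-hydroxy-3-methoxyphenyl)-3-methoxy-1-(2,4,6-trihydroxyphenyl)propan-1-one (both C-3 epimers) | COc1cc(C(OC)[C@@H](O)C(=O)c2c(O)cc(O)cc2O)ccc1O | intermediate
9 | (2R,3R)-3,5,7-trihydroxy-2-(4-hydroxy-3-methoxyphenyl)-2,3-dihydro-4H-chromen-4-one (dihydroisorhamnetin) | COc1cc([C@H]2Oc3cc(O)cc(O)c3C(=O)[C@@H]2O)ccc1O | intermediate
10 | (2R,3R)-3,5-dihydroxy-2-(4-hydroxy-3-methoxyphenyl)-7-(3-methylbut-2-enyloxy)-2,3-dihydro-4H-chromen-4-one | COc1cc([C@H]2Oc3cc(OCC=C(C)C)cc(O)c3C(=O)[C@@H]2O)ccc1O | target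

**Step count and risks**

Total step count: 5. Longest linear sequence: 5 steps (1 to 10; lactone 4 enters at step 3).

The three steps most likely to fail, in order of risk:

Step 4 (the one-pot double ring closure). The triketo ester may aromatize in the aldol sense to a resorcylate instead of the Claisen sense. The α-ketol may lose its C-3 configuration by enolization or methanol elimination during the basic stage. Ring C may not close cleanly. The fallback sets out from 3 and comes back at 9, with ring A taken ready-made. Phloroglucinol is converted with MOMCl and iPr2NEt into 1,3,5-tris(methoxymethoxy)benzene F1. F1 is lithiated between two of its ether groups (n-BuLi, THF, 0 °C) to give 2,4,6-tris(methoxymethoxy)phenyllithium F2. F2 is acylated by 3 at −78 °C; the two ortho substituents stop a second addition, giving [(2R,3S)-3-[4-(tert-butyldimethylsilyloxy)-3-methoxyphenyl]oxiran-2-yl][2,4,6-tris(methoxymethoxy)phenyl]methanone F3. HCl in MeOH at 50 °C then removes the acetal and silyl groups and closes ring C by benzylic 6-endo opening, giving 9.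

Step 3 (acylation of dianion 5). The dianion is poorly soluble and strongly basic, so it may deprotonate or open the glycidate, and the acidic product 6 may damage its own epoxide on handling. The fallback sets out from 3 and comes back at 6, building the pyrone ring after the C–C bond. Commercial 2,2,6-trimethyl-4H-1,3-dioxin-4-one is acetylated at its methyl group (LiN(SiMe3)2, then N-acetylimidazole) to 2,2-dimethyl-6-(2-oxopropyl)-4H-1,3-dioxin-4-one F4. F4, after double deprotonation with LiN(iPr)2, is acylated at its terminal methyl by 3 to give 6-{4-[(2R,3S)-3-[4-(tert-butyldimethylsilyloxy)-3-methoxyphenyl]oxiran-2-yl]-2,4-dioxobutyl}-2,2-dimethyl-4H-1,3-dioxin-4-one F5. Heating F5 in toluene at 110 °C expels acetone (retro-hetero-Diels–Alder), and O-cyclization onto the 5-enol oxygen under neutral conditions builds the 4-hydroxy-2-pyrone ring, giving 6.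

Step 5 (regioselective prenylation). Some 4'-O- or bis-alkylation, base-induced C-2 epimerization or air oxidation to the flavonol may lower the yield. The fallback sets out from 4 (and uses 3) and comes back at 10, placing the ether before the rings are made. Lactone 4 is O-alkylated under Mitsunobu conditions (3-methylbut-2-en-1-ol, PPh3, DIAD, THF, 0 °C) to 6-methyl-4-(3-methylbut-2-enyloxy)-2H-pyran-2-one F6. F6 is deprotonated at its 6-methyl group (LiN(iPr)2, −78 °C) and acylated by 3 to give 6-{2-[(2R,3S)-3-[4-(tert-butyldimethylsilyloxy)-3-methoxyphenyl]oxiran-2-yl]-2-oxoethyl}-4-(3-methylbut-2-enyloxy)-2H-pyran-2-one F7. The Mg(OMe)2 recyclization of F7 in MeOH, finished with AcOH at 50 °C to spare the allylic ether, then gives 10 directly, because the pyrone 4-oxygen ends up para to the acyl group.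

**Further compounds**

F1 | step 4 | 1,3,5-tris(methoxymethoxy)benzene | COCOc1cc(OCOC)cc(OCOC)c1
F2 | step 4 | 2,4,6-tris(methoxymethoxy)phenyllithium | [Li]c1c(OCOC)cc(OCOC)cc1OCOC
F3 | step 4 | [(2R,3S)-3-[4-(tert-butyldimethylsilyloxy)-3-methoxyphenyl]oxiran-2-yl][2,4,6-tris(methoxymethoxy)phenyl]methanone | COCOc1cc(OCOC)c(C(=O)[C@@H]2O[C@H]2c2ccc(O[Si](C)(C)C(C)(C)C)c(OC)c2)c(OCOC)c1
F4 | step 3 | 2,2-dimethyl-6-(2-oxopropyl)-4H-1,3-dioxin-4-one | CC(=O)CC1=CC(=O)OC(C)(C)O1
F5 | step 3 | 6-{4-[(2R,3S)-3-[4-(tert-butyldimethylsilyloxy)-3-methoxyphenyl]oxiran-2-yl]-2,4-dioxobutyl}-2,2-dimethyl-4H-1,3-dioxin-4-one | CC1(C)OC(CC(=O)CC(=O)[C@@H]2O[C@H]2c2ccc(O[Si](C)(C)C(C)(C)C)c(OC)c2)=CC(=O)O1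
F6 | step 5 | 6-methyl-4-(3-methylbut-2-enyloxy)-2H-pyran-2-one | CC1=CC(OCC=C(C)C)=CC(=O)O1
F7 | step 5 | 6-{2-[(2R,3S)-3-[4-(tert-butyldimethylsilyloxy)-3-methoxyphenyl]oxiran-2-yl]-2-oxoethyl}-4-(3-methylbut-2-enyloxy)-2H-pyran-2-one | CC(C)=CCOC1=CC(=O)OC(CC(=O)[C@@H]2O[C@H]2c2ccc(O[Si](C)(C)C(C)(C)C)c(OC)c2)=C1
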